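**Retrosynthetic overview**

1. Locants: ring A is the acyl-trione ring with spiro carbon C3 between C2=O (next to the gem-diprenyl carbon C1) and C4=O (next to the acyl-bearing C5); ring B is the cyclohexane C3–C7–C8–C9–C13–C14 with carbinol C13(CH3)OH; ring C is the cyclopentane C8–C12–C11–C10–C9 with carbinol C12(CH3)OH.
2. Last disconnection: the silyl ether on the C12 oxygen. Key disconnection: C8–C9 (closes ring C) and C3–C14 (closes ring B) in one flask, with C3–C7 made between them by reductive alkylation; this takes the spiro-hydrindane back to the flat ring A trione and an acyclic C10 aldehyde.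
3. Enabling feature: carbinol carbon C13 lies between both new bonds (C9–C13–C14), the imprint of a 2,3-epoxy tosylate whose one oxygen serves twice (opened at C9, re-closed onto C14, opened there by C3). C8 is α to C7, which can be an aldehyde carbon before it becomes the CH2 on C3, and C3 is a carbon acid between C2=O and C4=O that can take two alkyl groups.
4. The aldehyde comes from (R)-linalool (C12 from the chiral pool) by allylic oxidation, Sharpless epoxidation (C13 and, after inversion, C9), tosylation, hydroboration–oxidation and alcohol oxidation; ring A comes from phloroglucinol by acylation and geminal diprenylation.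
5. Order of ring formation: ring A (dearomatised trione) first, ring C next (5-exo-tet), ring B last (6-endo-tet at C14, creating the spiro centre).

Key step: step 9

Assumption: (R)-(−)-linalool is taken as a commercial starting material of high enantiomeric purity, and the trione ring is drawn in one enol form that stands for all its tautomers.

**Route**

Step 1
Reactants: 1 phloroglucinol
Product: 2 phlorisovalerophenone
Conditions: isovaleryl chloride, AlCl3, PhNO2, rt to 60 °C; then ice, aq. HCl
Reagents that add atoms: isovaleryl chloride (3-methylbutanoyl chloride), CC(C)CC(=O)Cl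
Why: Friedel–Crafts acylation of the activated arene; the acyl group deactivates the ring, so the reaction should stop after one acylation, and no stereocentre is formed.

Step 2
Reactants: 2 phlorisovalerophenone
Product: 3 ring A trione (gem-diprenyl)
Conditions: prenyl bromide (2.1 equiv), NaOMe (2.1 equiv), MeOH, −10 °C to rt
Reagents that add atoms: prenyl bromide (1-bromo-3-methylbut-2-ene), CC(C)=CCBr
Why: Alkylative dearomatisation (geminal C-prenylation) of the acylphloroglucinol dianion: after the first C-alkylation the alkylated carbon should be the most nucleophilic site, so the second prenyl group should enter there and leave the opposite ring carbon (the later C3) free; no stereocentre is formed.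

Step 3
Reactants: 4 (R)-(−)-linalool
Product: 5 linalool triethylsilyl ether
Conditions: Et3SiOTf, 2,6-lutidine, CH2Cl2, −78 °C to 0 °C
Reagents that add atoms: triethylsilyl triflate, CC[Si](CC)(CC)OS(=O)(=O)C(F)(F)F
Why: Silylation of a tertiary alcohol with a silyl triflate; the stereocentre (later C12) is untouched and the ether keeps this oxygen from attacking the epoxides later.

Step 4
Reactants: 5 linalool triethylsilyl ether
Product: 6 (E)-allylic alcohol
Conditions: SeO2 (cat.), t-BuOOH, CH2Cl2, rt
Reagents that add atoms: selenium dioxide (catalytic oxygen carrier), O=[Se]=O; tert-butyl hydroperoxide (terminal oxidant), CC(C)(C)OO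
Why: Selenium dioxide allylic oxidation (ene reaction, then 2,3-sigmatropic shift) should hydroxylate the (E)-methyl group of the trisubstituted alkene and leave the vinyl group, whose only allylic carbon is quaternary, untouched.

Step 5
Reactants: 6 (E)-allylic alcohol
Product: 7 (2R,3R)-epoxy alcohol
Conditions: Ti(OiPr)4 (10 mol %), D-(−)-diethyl tartrate (12 mol %), t-BuOOH, 4 Å molecular sieves, CH2Cl2, −20 °C
Reagents that add atoms: tert-butyl hydroperoxide, CC(C)(C)OO
Why: Sharpless asymmetric epoxidation: the titanium tartrate catalyst binds the allylic alcohol and D-(−)-diethyl tartrate should deliver oxygen to the face that gives the (2R,3R)-epoxide, which sets C13 and (before its inversion in step 9) C9; the vinyl group is no allylic alcohol and should not react.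

Step 6
Reactants: 7 (2R,3R)-epoxy alcohol
Product: 8 epoxy tosylate
Conditions: TsCl, Et3N, 4-(dimethylamino)pyridine (cat.), CH2Cl2, 0 °C
Reagents that add atoms: p-toluenesulfonyl chloride, Cc1ccc(cc1)S(=O)(=O)Cl
Why: Sulfonylation of the primary alcohol turns the epoxy alcohol into a 2,3-epoxy tosylate without touching the epoxide stereocentres.

Step 7
Reactants: 8 epoxy tosylate
Product: 9 primary alcohol
Conditions: 9-BBN, THF, 0 °C to rt; then aq. NaOAc, H2O2, 0 °C
Reagents that add atoms: hydrogen peroxide, OO
Why: Hydroboration–oxidation: the bulky dialkylborane adds boron to the terminal carbon of the only alkene, and buffered peroxide oxidation should give the primary alcohol with epoxide and tosylate intact.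

Step 8
Reactants: 9 primary alcohol
Product: 10 epoxy tosylate aldehyde
Conditions: [Pr4N][RuO4] (5 mol %), N-methylmorpholine N-oxide, 4 Å molecular sieves, CH2Cl2, rt
Reagents that add atoms: none
Why: Ley–Griffith oxidation of the primary alcohol to the aldehyde under neutral conditions that spare the epoxide, the tosylate and the silyl ether.

Step 9
Reactants: 10 epoxy tosylate aldehyde; 3 ring A trione (gem-diprenyl)
Product: 14 C12-O-triethylsilyl ether of the target, via oxiranyl cyclopentanecarbaldehyde 11 (not isolated), via alkylidene trione 12 (not isolated), via C-alkylated trione epoxide 13 (not isolated)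
Conditions: (S)-2-methylproline (20 mol %), i-Pr2NEt (1.2 equiv), DMSO, rt to 40 °C; then 3, Hantzsch ester (1.2 equiv), L-proline (10 mol %), rt; then DBU (2 equiv), 60 °C; one flask
Reagents that add atoms: none
Why: Proposed new method: the amino acid condenses with aldehyde 10 to an enamine whose α-carbon C8 opens the epoxide at its secondary carbon C9 (SN2 with inversion, the leaving oxygen assisted by hydrogen bonding), and the C13 alkoxide then displaces the neighbouring tosylate to give the terminal epoxide of 11; the closest known reaction is the aminocatalytic intramolecular α-alkylation of aldehydes with halide or sulfonate leaving groups, here extended to an epoxide. Aldehyde 11 and trione 3 then undergo the known three-component reductive alkylation of cyclic 1,3-diones (Knoevenagel condensation to 12, hydride transfer from the Hantzsch ester to 13), and the enolate carbon C3 of 13 opens the new epoxide at its CH2 carbon C14, a known type of intramolecular C-alkylation of 1,3-diones. Ring C closes 5-exo-tet (C8–C9) and ring B closes 6-endo-tet at the epoxide (C3–C14), the only carbon–carbon closure open to C3 because C13 is fully substituted and O-alkylation would need an eight-membered ring. C9 is set by inversion of the Sharpless epoxide, C13 keeps the epoxide oxygen and its configuration, and C8, being α to the aldehyde, should equilibrate through the enamine to the trans-1,2-disubstituted cyclopentane before the reduction freezes it. C3 is set in a chair-like transition state that should put the carbonyl next to the gem-diprenyl carbon equatorial, clear of the axial methyl group on C13, and the planar acyl-enol half axial. The step needs carbon (not the C12 oxygen) to attack C9, which the silyl ether secures, and attack at C9 rather than at the tosylate carbon, which the five-membered (against seven-membered) transition state should secure.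

Step 10
Reactants: 14 C12-O-triethylsilyl ether of the target
Product: 15 CNP0198642.3 (target)
Conditions: HF·pyridine, pyridine, THF, 0 °C to rt
Reagents that add atoms: none
Why: Fluoride-mediated cleavage of the tertiary triethylsilyl ether; no stereocentre is touched.

**Compound list**

1 | phloroglucinol (benzene-1,3,5-triol) | Oc1cc(O)cc(O)c1 | starting material
2 | phlorisovalerophenone, 3-methyl-1-(2,4,6-trihydroxyphenyl)butan-1-one | CC(C)CC(=O)c1c(O)cc(O)cc1O | intermediate
3 | ring A trione, 3,5-dihydroxy-2-(3-methylbutanoyl)-6,6-bis(3-methylbut-2-en-1-yl)cyclohexa-2,4-dien-1-one (achiral, one enol form) | CC(C)CC(=O)C1=C(O)C=C(O)C(CC=C(C)C)(CC=C(C)C)C1=O | intermediate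
4 | (R)-(−)-linalool, (3R)-3,7-dimethylocta-1,6-dien-3-ol | C=C[C@](C)(O)CCC=C(C)C | starting material
5 | (3R)-3,7-dimethyl-3-(triethylsilyloxy)octa-1,6-diene | C=C[C@](C)(O[Si](CC)(CC)CC)CCC=C(C)C | intermediate
6 | (2E,6R)-2,6-dimethyl-6-(triethylsilyloxy)octa-2,7-dien-1-ol | C=C[C@](C)(O[Si](CC)(CC)CC)CC/C=C(\C)CO | intermediate
7 | {(2R,3R)-2-methyl-3-[(3R)-3-methyl-3-(triethylsilyloxy)pent-4-en-1-yl]oxiran-2-yl}methanol | C=C[C@](C)(O[Si](CC)(CC)CC)CC[C@H]1O[C@]1(C)CO | intermediate
8 | {(2R,3R)-2-methyl-3-[(3R)-3-methyl-3-(triethylsilyloxy)pent-4-en-1-yl]oxiran-2-yl}methyl 4-methylbenzenesulfonate | C=C[C@](C)(O[Si](CC)(CC)CC)CC[C@H]1O[C@]1(C)COS(=O)(=O)c2ccc(C)cc2 | intermediate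
9 | {(2R,3R)-3-[(3R)-5-hydroxy-3-methyl-3-(triethylsilyloxy)pentyl]-2-methyloxiran-2-yl}methyl 4-methylbenzenesulfonate | OCC[C@](C)(O[Si](CC)(CC)CC)CC[C@H]1O[C@]1(C)COS(=O)(=O)c2ccc(C)cc2 | intermediate
10 | {(2R,3R)-2-methyl-3-[(3R)-3-methyl-5-oxo-3-(triethylsilyloxy)pentyl]oxiran-2-yl}methyl 4-methylbenzenesulfonate | O=CC[C@](C)(O[Si](CC)(CC)CC)CC[C@H]1O[C@]1(C)COS(=O)(=O)c2ccc(C)cc2 | intermediate
11 | (1S,2R,5R)-2-methyl-5-[(2S)-2-methyloxiran-2-yl]-2-(triethylsilyloxy)cyclopentane-1-carbaldehyde | O=C[C@H]1[C@@H](CC[C@@]1(C)O[Si](CC)(CC)CC)[C@@]2(C)CO2 | intermediate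
12 | Knoevenagel adduct of 11 and 3: ring A carrying at C3 the exocyclic alkylidene C3=C7H–cyclopentyl (alkene geometry not defined; cyclopentane stereocentres as in 11) | CC(C)CC(=O)C1=C(O)C(=C[C@H]2[C@@H](CC[C@@]2(C)O[Si](CC)(CC)CC)[C@@]3(C)CO3)C(=O)C(CC=C(C)C)(CC=C(C)C)C1=O | intermediate
13 | 3,5-dihydroxy-4-{[(1S,2R,5R)-2-methyl-5-[(2S)-2-methyloxiran-2-yl]-2-(triethylsilyloxy)cyclopentyl]methyl}-2-(3-methylbutanoyl)-6,6-bis(3-methylbut-2-en-1-yl)cyclohexa-2,4-dien-1-one | CC(C)CC(=O)C1=C(O)C(C[C@H]2[C@@H](CC[C@@]2(C)O[Si](CC)(CC)CC)[C@@]3(C)CO3)=C(O)C(CC=C(C)C)(CC=C(C)C)C1=O | intermediate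
14 | C12-O-triethylsilyl ether of the target (spiro centre C3 S, C8 S, C9 R, C12 R, C13 R; trans-fused rings B and C; free equatorial C13 hydroxyl) | CC(C)=CCC1(CC=C(C)C)C(=O)[C@@]2(C[C@H]3[C@@H](CC[C@@]3(C)O[Si](CC)(CC)CC)[C@](C)(O)C2)C(=O)C(C(=O)CC(C)C)=C1O | intermediate
15 | CNP0198642.3: ring A acyl-trione (gem-diprenyl, isovaleryl, enol) spiro-fused at C3 (S) to the trans-hydrindane diol (C8 S, C9 R, C12 R, C13 R) | CC(C)=CCC1(CC=C(C)C)C(=O)[C@@]2(C[C@H]3[C@@H](CC[C@@]3(C)O)[C@](C)(O)C2)C(=O)C(C(=O)CC(C)C)=C1O | target

**Step count and risks**

Total: 10 steps. Longest linear sequence: 8 steps (4 to 15, steps 3 to 10).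

Steps most likely to fail:

Step 9. The enamine may fail to open the unactivated epoxide, may alkylate at the tosylate carbon, or may lose the β-silyloxy group by elimination; in the last stage the facial selectivity at C3 may be low. The fallback sets out from 10. Condensation with N,N-dimethylhydrazine should give the N,N-dimethylhydrazone of 10 F1. LiN(i-Pr)2 (THF, −78 °C to 0 °C) should form the aza-enolate, whose carbon opens the epoxide 5-exo-tet, after which the alkoxide closes onto the tosylate carbon (the known alkylation of metalated hydrazones by epoxides), to give the N,N-dimethylhydrazone of 11 F2. Hydrolysis with aqueous oxalic acid should release aldehyde 11, now isolated, where the fallback comes back to the route; 11 is then taken to 14 by the known reductive alkylation with 3 and Hantzsch ester and the DBU-mediated ring closure, run as separate operations.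

Step 2. The second prenylation may go to the free ring carbon (aromatic 3,5-diprenyl isomer) or to oxygen instead of to the carbon already alkylated. The fallback sets out from 2. Mono-bromination (N-bromosuccinimide, MeCN, 0 °C) should give 1-(3-bromo-2,4,6-trihydroxyphenyl)-3-methylbutan-1-one F3, in which one of the two equivalent ring carbons is blocked. Prenyl bromide and NaOMe can then dialkylate only the remaining carbon, giving the bromo gem-diprenyl trione F4. Zn dust in AcOH (reductive dehalogenation of a 2-halo-1,3-dione) should remove bromine, and the fallback comes back at 3.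

Step 4. Conversion may be low, over-oxidation to the enal may occur, and the silyl ether may be partly lost. The fallback sets out from 5. Selective ozonolysis of the electron-rich trisubstituted alkene (O3, one equivalent, CH2Cl2–pyridine, −78 °C; then Me2S) should give (4R)-4-methyl-4-(triethylsilyloxy)hex-5-enal F5. Wittig olefination with Ph3P=C(CH3)CO2Et should give ethyl (2E,6R)-2,6-dimethyl-6-(triethylsilyloxy)octa-2,7-dienoate F6. Reduction with i-Bu2AlH (CH2Cl2, −78 °C) should give the allylic alcohol, and the fallback comes back at 6.

Further compounds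
F1 | step 9 | N,N-dimethylhydrazone of 10 | CN(C)/N=C/C[C@](C)(O[Si](CC)(CC)CC)CC[C@H]1O[C@]1(C)COS(=O)(=O)c2ccc(C)cc2
F2 | step 9 | N,N-dimethylhydrazone of 11 | CN(C)/N=C/[C@H]1[C@@H](CC[C@@]1(C)O[Si](CC)(CC)CC)[C@@]2(C)CO2
F3 | step 2 | 1-(3-bromo-2,4,6-trihydroxyphenyl)-3-methylbutan-1-one | CC(C)CC(=O)c1c(O)cc(O)c(Br)c1O
F4 | step 2 | 4-bromo-3,5-dihydroxy-2-(3-methylbutanoyl)-6,6-bis(3-methylbut-2-en-1-yl)cyclohexa-2,4-dien-1-one | CC(C)CC(=O)C1=C(O)C(Br)=C(O)C(CC=C(C)C)(CC=C(C)C)C1=O
F5 | step 4 | (4R)-4-methyl-4-(triethylsilyloxy)hex-5-enal | C=C[C@](C)(O[Si](CC)(CC)CC)CCC=O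
F6 | step 4 | ethyl (2E,6R)-2,6-dimethyl-6-(triethylsilyloxy)octa-2,7-dienoate | C=C[C@](C)(O[Si](CC)(CC)CC)CC/C=C(\C)C(=O)OCC
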